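Readings and results come from a simulation for substances that don't exist; the scatter is artificial.

Your hunch, that substrate hardly matters and so the elm run will be through by 24 min, falls into a trap. The larch run does make 0.227 M of target in that time, more than the 0.170 M of substrate charged to elm, but elm starts with c(partner) at 0.250 M, not 0.750 M.

| setting | larch | oak | alder | maple | elm |
|---|---|---|---|---|---|
| substrate | 0.500 M | 0.300 M | 0.500 M | 0.250 M | 0.170 M |
| partner | 0.750 M | 0.550 M | 0.750 M | 0.750 M | 0.250 M |
| free catalyst | 0.0250 M | 0.0250 M | 0.0250 M | 0.0250 M | 0.0250 M |
| target |  |  | 0.150 M |  |  |
| time |  |  |  |  | 24 min |

- larch run (time / min: [target] / M): 1.8: 0.021; 5.5: 0.058; 11: 0.114; 17: 0.168; 24: 0.227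
- oak run (time / min: [target] / M): 1.8: 0.015; 5.5: 0.041; 11: 0.087; 17: 0.135; 24: 0.186
- alder run (time / min: [target] / M): 1.8: 0.170; 5.5: 0.209; 11: 0.263; 17: 0.313; 24: 0.384
- maple run (time / min: [target] / M): 1.8: 0.021; 5.5: 0.052; 11: 0.099; 17: 0.153; 24: 0.200

(standard deviation of a reading: 0.003 M)

1. how the opening rate goes with [partner] round the charge of the larch run: the exponent of the rate at two percent of substrate gone to target
2. how the opening rate goes with [substrate] round the charge of the larch run: the exponent of the rate at two percent of substrate gone to target (one fixed amount of target, the same in the runs compared)
3. the oak run starts with 0.200 M less of substrate and of partner than the larch run, and with no target. Compared where both hold the same amount of substrate, once fifteen percent of what the oak run was charged with has turned into target, is the oak run faster, slower or alike (within a tenth)?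
4. target in the elm run at 24 min, as a share of the substrate charged
5. which of these the readings show (nothing beyond the main steps / the catalyst rests as a dimer / two substrates go astray together / the second partner pairs with itself)

- Overall: substrate + partner -> target, with free catalyst as catalyst.
- Constant volume, constant temperature.
- The analysis sees a species whether free or bound.
- "The second partner" is partner.
- An order is taken over about fifteen percent of the charge, up and down.

So you need to know what partner is worth. Larch against oak won't tell you, since both charges change at once, so go in two steps, using the readings at 11 min. Larch and maple share c(partner), and larch has twice the substrate, yet they stand at 0.114 M and 0.099 M. That gives a substrate exponent of 0.204, taken over a wide span, so I treat it as an upper mark for ord_S. Maple and oak differ mainly in partner, and correcting their gap for substrate gives the partner exponent 0.536, the apparent order, meaning the power of c(partner) that the rate follows. The scatter of one oak reading moves it by 0.111.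

Now elm, without any integral. Larch averages 0.0104 M/min over that stretch, at mid-stretch c(partner) 0.693 M and c(substrate) 0.443 M. Scale that rate by the two powers. At elm's charge it gives 0.118 M of target by 24 min, too much, since the charge doesn't last. Redone at the mid-run concentrations this implies, it gives 0.0939 M, too little. Their mean is 62.5% of the substrate charged.

For the comparison at equal substrate, slopes won't do, because the point asked lies late in larch, beyond the 0.200 M of substrate it uses to come down to oak's charge. Having used that much, larch also holds oak's charge of partner, and the two flasks use both one for one, so at equal substrate they hold equal c(partner). They then differ in the target already made and in how long the catalyst has worked. For target, look at alder, which is larch's charge with target added: between its first and last readings it gains 0.214 M against larch's 0.206 M, a ratio of 1.04. I have no separate test of the catalyst's age, so alike is my judgement. An exponent near a square root, for a partner consumed one molecule at a time, makes me pick partner pairing with itself, with the free part following the root of the charge.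

The forecast, made from the same runs, differs from me on the exponent and the cause: 0.37 for partner, 0.08 for substrate, alike, 65% for elm, and nothing beyond the main steps, in its words “No extra step is needed”.

The flask gives 0.53 for partner, 0.065 for substrate, alike, 62.1% for elm, and the second partner pairs with itself.

    free catalyst + substrate → catalyst-substrate complex (15.30 /M/min)
    catalyst-substrate complex + partner → loaded catalyst (2.868 /M/min)
    loaded catalyst → target + free catalyst (57.42 /min)
    2 partner ⇌ idle reagent dimer, settled at all times (11.60 /M)

The partner exponent 0.536 stands beside the 0.53 of the flask. The catalyst-substrate complex meets free partner, and of the 0.750 M charged to larch, 0.160 M is free at the start, the rest sitting as idle reagent dimer. Without that pairing the exponent rises to 0.72, and the elm run at 24 min reaches 93.4% of its substrate instead of 62.1%.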